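**Plan**

1. Numbering used throughout: C1 = methyl-bearing ring-fusion carbon, C2 and C3 = the CH2 groups of the five-membered ring, C4 = isopropyl carbon, C5 = carbinol ring-fusion carbon, C6, C7 = ester carbon, C8(CH3)=C9, C10.
2. Retrosynthesis: the aroyl–O bond and the C7 oxygen are removed first (acylation, ketone reduction, allylic oxidation), then the C1–C2 bond of the five-membered ring is cut, then the C4–C5 bond.
3. Enabling feature: quaternary C1 belongs to both rings and is flanked in the seven-membered ring by C10–C9=C8(CH3). It can therefore be the end of a C1=C10–C9=C8 diene that a C2 radical, tethered through C3–C4 to C5, attacks; the allyl radical then returns the C8=C9 alkene.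
4. Forward order: the seven-membered ring is made first (4-methylanisole, Birch reduction, one-carbon ring expansion to 2,5-dimethylcyclohepta-2,4-dienone). The side chain is joined at C5 by allylboration, and the five-membered ring closes last by 5-exo radical cyclisation.
5. Stereochemistry: C4 and C5 come from a catalytic asymmetric (E)-γ-isopropylallylboration (closed chair, chiral biphenol). C1 follows from C5 through the enforced cis ring fusion. C7 follows from the C5 hydroxyl by internal hydride delivery.

Key step: step 10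

Assumption: one enantiomer of 3,3'-dibromo-1,1'-bi-2-naphthol gives the (1S) carbinol in step 6, by analogy with aryl methyl ketones (the alkenyl carbon C1 in the place of the aryl group); the first run shows which one to use.

**Route**

Step 1
Reactants: 1 4-methylanisole
Product: 2 1-methoxy-4-methylcyclohexa-1,4-diene
Conditions: Li, liq. NH3, t-BuOH, THF, −78 to −33 °C; NH4Cl
Reagents that add atoms: none
Why: Birch reduction of an alkyl anisole stops at the 2,5-dihydro stage with both substituted carbons left on the double bonds, which gives the enol ether/alkene pair needed for a site-selective carbene addition.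

Step 2
Reactants: 2 1-methoxy-4-methylcyclohexa-1,4-diene; 3 1,1-dichloroethane
Product: 4 7-chloro-1-methoxy-4,7-dimethylbicyclo[4.1.0]hept-3-ene (racemic, both C7 epimers)
Conditions: n-BuLi, Et2O, −40 → −20 °C
Reagents that add atoms: none
Why: 1,1-Dichloroethyllithium loses LiCl to chloro(methyl)carbene, an electrophilic carbene that should cyclopropanate the electron-rich enol ether double bond in preference to the methyl-substituted alkene (carbene [2+1] cycloaddition; both C7 epimers are usable because this centre is destroyed in step 3).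

Step 3
Reactants: 4 7-chloro-1-methoxy-4,7-dimethylbicyclo[4.1.0]hept-3-ene
Product: 6 2,5-dimethylcyclohepta-2,4-dien-1-one, via skipped 2,5-dienone 5 (not isolated)
Conditions: NaHCO3, 1,4-dioxane/H2O, reflux; then DBU (0.2 equiv), PhMe, rt
Reagents that add atoms: water O
Why: Methoxy-assisted loss of chloride with opening of the three-membered ring (cyclopropyl-to-allyl cation ring expansion) and hydrolysis of the oxocarbenium ion should give the α-methyl enone 5, which DBU equilibrates through the extended dienolate to the linearly conjugated 2,4-dienone.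

Step 4
Reactants: 7 ethyl (2E)-4-methylpent-2-enoate
Product: 8 (2E)-4-methylpent-2-en-1-ol
Conditions: i-Bu2AlH (2.2 equiv), CH2Cl2, −78 → 0 °C; aq. potassium sodium tartrate
Reagents that add atoms: none
Why: i-Bu2AlH reduces the enoate 1,2 to the allylic alcohol at low temperature and leaves the (E)-alkene untouched (hydride reduction of an ester).

Step 5
Reactants: 8 (2E)-4-methylpent-2-en-1-ol
Product: 10 2-[(2E)-4-methylpent-2-en-1-yl]-1,3,2-dioxaborinane, via allylboronic acid 9 (not isolated)
Conditions: B2(OH)4, Pd(MeCN)4(BF4)2 (2 mol %), DMSO/MeOH, rt; then 1,3-propanediol, MgSO4, pentane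
Reagents that add atoms: tetrahydroxydiboron OB(O)B(O)O; 1,3-propanediol OCCCO
Why: Palladium-catalysed borylation of an allylic alcohol with tetrahydroxydiboron runs through a π-allylpalladium intermediate and should give the linear (E)-allylboronic acid, which is condensed at once with the diol to a storable six-membered boronate that still exchanges with a biphenol.

Step 6
Reactants: 6 2,5-dimethylcyclohepta-2,4-dien-1-one; 10 2-[(2E)-4-methylpent-2-en-1-yl]-1,3,2-dioxaborinane
Product: 11 (1S)-2,5-dimethyl-1-[(3S)-4-methylpent-1-en-3-yl]cyclohepta-2,4-dien-1-ol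
Conditions: 3,3'-dibromo-1,1'-bi-2-naphthol (10 mol %; catalyst enantiomer chosen for the (1S) carbinol), t-BuOH (2 equiv), PhMe/PhCF3, rt; aq. NaHCO3, chromatography on base-washed silica
Reagents that add atoms: none
Why: This is a chiral biphenol-catalysed asymmetric allylboration of a ketone (crotylboration type) in which the γ-carbon attacks the carbonyl through a closed chair with the (E)-isopropyl group and the alkenyl carbon C1 equatorial and the C6 methylene axial, which sets the anti C4/C5 relationship that later becomes the cis isopropyl/hydroxyl pair, while the boron-bound biphenol selects the carbonyl face and so the (S) carbinol centre.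

Step 7
Reactants: 11 (1S)-2,5-dimethyl-1-[(3S)-4-methylpent-1-en-3-yl]cyclohepta-2,4-dien-1-ol
Product: 12 triethyl({(1S)-2,5-dimethyl-1-[(3S)-4-methylpent-1-en-3-yl]cyclohepta-2,4-dien-1-yl}oxy)silane
Conditions: TESOTf, 2,6-lutidine, CH2Cl2, −78 → 0 °C
Reagents that add atoms: triethylsilyl trifluoromethanesulfonate CC[Si](CC)(CC)OS(=O)(=O)C(F)(F)F
Why: Silyl triflate/lutidine silylation of a hindered tertiary alcohol, chosen because the ether blocks tetrahydrofuran formation when C2 is activated in step 9 and makes the dienylic carbinol less prone to ionise.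

Step 8
Reactants: 12 triethyl({(1S)-2,5-dimethyl-1-[(3S)-4-methylpent-1-en-3-yl]cyclohepta-2,4-dien-1-yl}oxy)silane
Product: 14 (3R)-3-[(1S)-2,5-dimethyl-1-(triethylsilyloxy)cyclohepta-2,4-dien-1-yl]-4-methylpentan-1-ol, via B-alkyl-9-BBN adduct 13 (not isolated)
Conditions: 9-BBN, THF, 0 °C → rt; then NaOH, H2O2, 0 °C → rt
Reagents that add atoms: hydrogen peroxide OO
Why: 9-BBN should hydroborate the monosubstituted vinyl group anti-Markovnikov and leave the trisubstituted diene alone, and alkaline peroxide then gives the primary alcohol (hydroboration–oxidation); C4 is untouched and its descriptor changes only because the side chain loses priority.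

Step 9
Reactants: 14 (3R)-3-[(1S)-2,5-dimethyl-1-(triethylsilyloxy)cyclohepta-2,4-dien-1-yl]-4-methylpentan-1-ol
Product: 15 triethyl({(1S)-1-[(3R)-1-iodo-4-methylpentan-3-yl]-2,5-dimethylcyclohepta-2,4-dien-1-yl}oxy)silane
Conditions: I2, PPh3, imidazole, CH2Cl2, 0 °C → rt
Reagents that add atoms: iodine [I][I]
Why: Appel iodination of the primary alcohol under imidazole-buffered conditions, which the silyl ether and the acid-sensitive diene should tolerate.

Step 10
Reactants: 15 triethyl({(1S)-1-[(3R)-1-iodo-4-methylpentan-3-yl]-2,5-dimethylcyclohepta-2,4-dien-1-yl}oxy)silane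
Product: 17 (3R,3aS,8aR)-6,8a-dimethyl-3-(propan-2-yl)-2,3,4,5,8,8a-hexahydroazulen-3a(1H)-ol, via silyl ether 16 (not isolated)
Conditions: Bu3SnH (1.3 equiv, syringe pump), AIBN (0.2 equiv), PhH (0.01 M), 80 °C; then Bu4NF, THF, 50 °C
Reagents that add atoms: none
Why: Iodine abstraction from 15 by the stannyl radical gives the primary C2 radical, which adds to C1, the end of the C1=C10–C9=C8 diene, and the resulting C10–C9–C8 allyl radical takes a hydrogen atom from the stannane to carry the chain. The closest known reaction type is the reductive tin hydride cyclisation of a hex-5-enyl-type alkyl radical onto the terminus of a conjugated diene, which tolerates formation of a quaternary carbon because an allyl radical is produced. The five-membered ring (C1 to C5) closes in the 5-exo-trig mode and the seven-membered ring is not changed. C1 is the only new stereocentre and is controlled by C5: the three-atom tether can reach C1 only on its own face, so the ring fusion is cis and the C1 methyl ends up syn to the C5 oxygen. The step needs attack at C1 and not C10 (allylic stabilisation, and the alternative 6-endo closure would give a strained bridged ring), closure before reduction (slow addition keeps the stannane dilute) and hydrogen return at the secondary C10 terminus, which gives the more stable trisubstituted C8=C9 alkene. Fluoride then removes the triethylsilyl group and precipitates the tin as Bu3SnF.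

Step 11
Reactants: 17 (3R,3aS,8aR)-6,8a-dimethyl-3-(propan-2-yl)-2,3,4,5,8,8a-hexahydroazulen-3a(1H)-ol
Product: 18 (3R,3aS,8aR)-6,8a-dimethyl-3-(propan-2-yl)-2,3,4,5,8,8a-hexahydroazulene-3a,5(1H)-diol (hydroxyl at C7, both C7 epimers)
Conditions: SeO2 (0.5 equiv), t-BuOOH (3 equiv), CH2Cl2, rt
Reagents that add atoms: selenium dioxide O=[Se]=O; tert-butyl hydroperoxide CC(C)(C)OO
Why: Riley oxidation (ene reaction, then [2,3]-sigmatropic shift) attacks at the more substituted end of a trisubstituted alkene and prefers a ring CH2 over a methyl group, so oxygen should enter at C7 with the alkene returned to C8=C9; the C7 configuration does not matter here.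

Step 12
Reactants: 18 (3R,3aS,8aR)-6,8a-dimethyl-3-(propan-2-yl)-2,3,4,5,8,8a-hexahydroazulene-3a,5(1H)-diol
Product: 19 (3R,3aS,8aR)-3a-hydroxy-6,8a-dimethyl-3-(propan-2-yl)-2,3,3a,4,8,8a-hexahydroazulen-5(1H)-one
Conditions: Dess–Martin periodinane, NaHCO3, CH2Cl2, 0 °C → rt
Reagents that add atoms: none
Why: Dess–Martin oxidation converts only the secondary allylic alcohol and gives the conjugated enone under buffered, non-basic conditions that should avoid retro-aldol cleavage or dehydration of the β-hydroxy ketone.

Step 13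
Reactants: 19 (3R,3aS,8aR)-3a-hydroxy-6,8a-dimethyl-3-(propan-2-yl)-2,3,3a,4,8,8a-hexahydroazulen-5(1H)-one
Product: 20 (3R,3aS,5R,8aR)-6,8a-dimethyl-3-(propan-2-yl)-2,3,4,5,8,8a-hexahydroazulene-3a,5(1H)-diol
Conditions: Me4NBH(OAc)3, MeCN/AcOH (1:1), −20 → 0 °C
Reagents that add atoms: none
Why: Evans–Saksena reduction, in which the C5 hydroxyl exchanges onto boron and delivers hydride to the carbonyl face on its own side, so the new C7 hydroxyl should be trans (1,3-anti) to the C5 hydroxyl, i.e. (R) at C7, with no conjugate reduction because the acetoxyborohydride reacts only when bound.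

Step 14
Reactants: 20 (3R,3aS,5R,8aR)-6,8a-dimethyl-3-(propan-2-yl)-2,3,4,5,8,8a-hexahydroazulene-3a,5(1H)-diol; 21 3,4-dimethoxybenzoyl chloride
Product: 22 (3R,3aS,5R,8aR)-3a-hydroxy-6,8a-dimethyl-3-(propan-2-yl)-1,2,3,3a,4,5,8,8a-octahydroazulen-5-yl 3,4-dimethoxybenzoate
Conditions: Et3N, DMAP (cat.), CH2Cl2, 0 °C → rt
Reagents that add atoms: none
Why: DMAP-catalysed acylation should take place only at the secondary allylic hydroxyl because the tertiary ring-fusion hydroxyl is too hindered (chemoselective esterification), with no change at C7.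

**Compound list**

1 | 4-methylanisole | COc1ccc(C)cc1 | starting material
2 | 1-methoxy-4-methylcyclohexa-1,4-diene | COC1=CCC(C)=CC1 | intermediate
3 | 1,1-dichloroethane | CC(Cl)Cl | starting material
4 | 7-chloro-1-methoxy-4,7-dimethylbicyclo[4.1.0]hept-3-ene (racemic, both C7 epimers) | COC12CC=C(C)CC1C2(C)Cl | intermediate
5 | 2,5-dimethylcyclohepta-2,5-dien-1-one | O=C1CC=C(C)CC=C1C | intermediate (not isolated)
6 | 2,5-dimethylcyclohepta-2,4-dien-1-one | O=C1CCC(C)=CC=C1C | intermediate
7 | ethyl (2E)-4-methylpent-2-enoate | CCOC(=O)/C=C/C(C)C | starting material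
8 | (2E)-4-methylpent-2-en-1-ol | CC(C)/C=C/CO | intermediate
9 | [(2E)-4-methylpent-2-en-1-yl]boronic acid | CC(C)/C=C/CB(O)O | intermediate (not isolated)
10 | 2-[(2E)-4-methylpent-2-en-1-yl]-1,3,2-dioxaborinane | CC(C)/C=C/CB1OCCCO1 | intermediate
11 | (1S)-2,5-dimethyl-1-[(3S)-4-methylpent-1-en-3-yl]cyclohepta-2,4-dien-1-ol | O[C@]1([C@@H](C(C)C)C=C)CCC(C)=CC=C1C | intermediate
12 | triethyl({(1S)-2,5-dimethyl-1-[(3S)-4-methylpent-1-en-3-yl]cyclohepta-2,4-dien-1-yl}oxy)silane | CC[Si](CC)(CC)O[C@]1([C@@H](C(C)C)C=C)CCC(C)=CC=C1C | intermediate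
13 | 9-{(3R)-3-[(1S)-2,5-dimethyl-1-(triethylsilyloxy)cyclohepta-2,4-dien-1-yl]-4-methylpentyl}-9-borabicyclo[3.3.1]nonane | CC[Si](CC)(CC)O[C@]1([C@@H](C(C)C)CCB2C3CCCC2CCC3)CCC(C)=CC=C1C | intermediate (not isolated)
14 | (3R)-3-[(1S)-2,5-dimethyl-1-(triethylsilyloxy)cyclohepta-2,4-dien-1-yl]-4-methylpentan-1-ol | CC[Si](CC)(CC)O[C@]1([C@@H](C(C)C)CCO)CCC(C)=CC=C1C | intermediate
15 | triethyl({(1S)-1-[(3R)-1-iodo-4-methylpentan-3-yl]-2,5-dimethylcyclohepta-2,4-dien-1-yl}oxy)silane | CC[Si](CC)(CC)O[C@]1([C@@H](C(C)C)CCI)CCC(C)=CC=C1C | intermediate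
16 | triethyl{[(3R,3aS,8aR)-6,8a-dimethyl-3-(propan-2-yl)-2,3,4,5,8,8a-hexahydroazulen-3a(1H)-yl]oxy}silane (cis-fused) | CC1=CC[C@@]2(C)CC[C@H](C(C)C)[C@@]2(O[Si](CC)(CC)CC)CC1 | intermediate (not isolated)
17 | (3R,3aS,8aR)-6,8a-dimethyl-3-(propan-2-yl)-2,3,4,5,8,8a-hexahydroazulen-3a(1H)-ol (cis-fused; OH, C1 methyl and isopropyl on one face of the five-membered ring) | CC1=CC[C@@]2(C)CC[C@H](C(C)C)[C@@]2(O)CC1 | intermediate
18 | (3R,3aS,8aR)-6,8a-dimethyl-3-(propan-2-yl)-2,3,4,5,8,8a-hexahydroazulene-3a,5(1H)-diol (both C7 epimers) | OC1C[C@]2(O)[C@@H](C(C)C)CC[C@]2(C)CC=C1C | intermediate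
19 | (3R,3aS,8aR)-3a-hydroxy-6,8a-dimethyl-3-(propan-2-yl)-2,3,3a,4,8,8a-hexahydroazulen-5(1H)-one | O=C1C[C@]2(O)[C@@H](C(C)C)CC[C@]2(C)CC=C1C | intermediate
20 | (3R,3aS,5R,8aR)-6,8a-dimethyl-3-(propan-2-yl)-2,3,4,5,8,8a-hexahydroazulene-3a,5(1H)-diol (C7 OH trans to C5 OH) | O[C@@H]1C[C@]2(O)[C@@H](C(C)C)CC[C@]2(C)CC=C1C | intermediate
21 | 3,4-dimethoxybenzoyl chloride | COc1ccc(C(=O)Cl)cc1OC | starting material
22 | (3R,3aS,5R,8aR)-3a-hydroxy-6,8a-dimethyl-3-(propan-2-yl)-1,2,3,3a,4,5,8,8a-octahydroazulen-5-yl 3,4-dimethoxybenzoate | COc1ccc(C(=O)O[C@@H]2C[C@]3(O)[C@@H](C(C)C)CC[C@]3(C)CC=C2C)cc1OC | target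

**Step count and risks**

Total: 14 steps. Longest linear sequence: 12 steps from 4-methylanisole (steps 1–3 and 6–14); the boronate branch is steps 4–5.

Risk 1, step 10 (radical ring closure). The open-chain C2 radical may take hydrogen from the stannane, or shift a hydrogen intramolecularly, before it closes. The allyl radical may also take its hydrogen at the tertiary C8 end, which would leave the alkene at C9=C10. The fallback sets out from 15 and comes back at 16. The reductive chain is replaced by a cobalt-mediated, non-reductive radical cyclisation in which no hydrogen donor is present. Iodide 15 with Co(dmgH)2(py)Cl (cat.), i-Pr2NEt and blue light in MeCN should close in the same 5-exo sense and lose a C7 hydrogen to the divalent cobalt, giving the conjugated ring diene silyl ether F1 (C7=C8–C9=C10). 1,4-Hydrogenation of this cisoid diene with H2 and (η6-naphthalene)Cr(CO)3 adds hydrogen at the two diene ends (C7 and C10) and leaves the double bond in the middle, giving 16 with the alkene fixed at C8=C9. Desilylation as in step 10 then gives 17.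

Risk 2, step 6 (asymmetric allylboration). Addition of the γ-branched boronate to the hindered, conjugated ketone may be slow. The catalyst may discriminate poorly between the two carbonyl faces, or the chair may not distinguish the two ring flanks, which would erode the ee or the anti relationship. The fallback sets out from 8 and 6 and comes back at 14, so steps 7 and 8 are not needed. It is a reagent-controlled homoaldol addition of a lithiated allyl carbamate. Alcohol 8 is carbamoylated (NaH, N,N-diisopropylcarbamoyl chloride, THF) to (2E)-4-methylpent-2-en-1-yl N,N-diisopropylcarbamate F2. Deprotonation with n-BuLi/(−)-sparteine (or its (+)-surrogate, chosen to give the (1S) carbinol), transmetallation with Ti(OiPr)4 and addition of 6 should give the anti-configured (Z)-enol carbamate F3 through a chair closed by titanium, with C2 already oxygenated. Silylation (TESOTf, 2,6-lutidine) gives the silyl ether F4. MeLi cleaves the carbamate to the enolate, which is protonated to the aldehyde F5, and NaBH4 reduces this to 14.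

Risk 3, step 11 (allylic oxidation). The ene step may remove a hydrogen from the C8 methyl group in place of C7, and the allylic alcohol may be over-oxidised or the material lost. The fallback sets out from 17 and comes back at 18; oxygen is brought in at C9 and then transposed. Hydroboration–oxidation of 17 (BH3·SMe2; NaOH, H2O2) puts boron on the less substituted alkene carbon and gives the C9 alcohol F6. Dess–Martin oxidation gives the C9 ketone F7. Dehydrogenation with IBX (DMSO, 70 °C) can only go towards C8–C7, because C10 is flanked by quaternary C1, and gives the transposed enone F8. H2O2/NaOH gives the epoxy ketone F9, and Wharton transposition (N2H4·H2O, AcOH, MeOH) gives allylic alcohol 18 with oxygen at C7 and the alkene at C8=C9.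

**Further compounds**

F1 | step 10 | triethyl{[(3R,3aS,8aR)-6,8a-dimethyl-3-(propan-2-yl)-1,2,3,3a,4,8a-hexahydroazulen-3a-yl]oxy}silane (C7=C8–C9=C10 diene) | C1=C(C)C=C[C@@]2(C)CC[C@H](C(C)C)[C@@]2(O[Si](CC)(CC)CC)C1
F2 | step 6 | (2E)-4-methylpent-2-en-1-yl N,N-di(propan-2-yl)carbamate | CC(C)/C=C/COC(=O)N(C(C)C)C(C)C
F3 | step 6 | (1Z,3S)-3-[(1S)-1-hydroxy-2,5-dimethylcyclohepta-2,4-dien-1-yl]-4-methylpent-1-en-1-yl N,N-di(propan-2-yl)carbamate | O[C@]1([C@@H](C(C)C)/C=C\OC(=O)N(C(C)C)C(C)C)CCC(C)=CC=C1C
F4 | step 6 | (1Z,3S)-3-[(1S)-2,5-dimethyl-1-(triethylsilyloxy)cyclohepta-2,4-dien-1-yl]-4-methylpent-1-en-1-yl N,N-di(propan-2-yl)carbamate | CC[Si](CC)(CC)O[C@]1([C@@H](C(C)C)/C=C\OC(=O)N(C(C)C)C(C)C)CCC(C)=CC=C1C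
F5 | step 6 | (3R)-3-[(1S)-2,5-dimethyl-1-(triethylsilyloxy)cyclohepta-2,4-dien-1-yl]-4-methylpentanal | CC[Si](CC)(CC)O[C@]1([C@@H](C(C)C)CC=O)CCC(C)=CC=C1C
F6 | step 11 | (3R,3aS,8aR)-6,8a-dimethyl-3-(propan-2-yl)octahydroazulene-3a,7(1H)-diol (hydroxyl at C9; C8 and C9 configuration not defined) | CC1C(O)C[C@@]2(C)CC[C@H](C(C)C)[C@@]2(O)CC1
F7 | step 11 | (3R,3aS,8aR)-3a-hydroxy-6,8a-dimethyl-3-(propan-2-yl)octahydroazulen-7(1H)-one (C9 ketone; C8 configuration not defined) | CC1C(=O)C[C@@]2(C)CC[C@H](C(C)C)[C@@]2(O)CC1
F8 | step 11 | (3R,3aS,8aR)-3a-hydroxy-6,8a-dimethyl-3-(propan-2-yl)-2,3,3a,4,8,8a-hexahydroazulen-7(1H)-one (C9 ketone, C7=C8 alkene) | O=C1C[C@@]2(C)CC[C@H](C(C)C)[C@@]2(O)CC=C1C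
F9 | step 11 | 7,8-epoxide of F8 (C9 ketone, oxirane across C7–C8; epoxide configuration not defined) | O=C1C[C@@]2(C)CC[C@H](C(C)C)[C@@]2(O)CC3OC13C
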